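The green run stands still by its end: bis adduct reads 18.3% at 5.00 h and 18.5% at 8.00 h, against a scatter of 0.5 percentage points, while solid substrate is still there at 15.8%. So reagent looks like the limiting reagent in green. Green reads 74.0% for the reagent share, the fraction of the reagent charge found in bis adduct at the end, with two reagent counted per bis adduct. The amber run reads 70.0%.

| flask | solid substrate | reagent | remark | time |
|---|---|---|---|---|
| green | 0.10 M | 0.50 equiv | run made earlier |  |
| amber | 0.075 M | 0.50 equiv | run made earlier |  |
| Tuesday's | 0.15 M | 0.500 equiv |  | 12 h |
| Friday's | 0.15 M | 1.20 equiv |  | 12 h |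
| Sunday's | 0.15 M | 2.50 equiv |  | 12 h |

- green (time / h: bis adduct / %, single product / %, solid substrate / %): 0.500: 6.4, 1.9, 59.8; 0.833: 8.5, 2.3, 45.3; 1.33: 11.0, 1.1, 34.0; 2.00: 13.0, 1.1, 25.5; 3.00: 16.2, 0.5, 20.4; 5.00: 18.3, 0.1, 17.3; 8.00: 18.5, 1.3, 15.8
- amber (time / h: bis adduct / %, single product / %, solid substrate / %): 0.500: 5.2, 2.1, 48.3; 0.833: 7.8, 0.5, 30.6; 1.33: 9.9, 0.4, 16.3; 2.00: 13.3, 0, 7.3; 3.00: 15.1, 0, 1.1; 5.00: 17.1, 0.5, 0.1; 8.00: 17.5, 0, 0

(standard deviation of a reading: 0.5 percentage points)

- solid substrate is a solid; its amount is given per volume of the solution
- at the start none of the solid substrate is in solution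

* bis adduct at the end, in percent of the solid substrate charged, for each flask in turn (Tuesday's, Friday's, Sunday's)

You can do two extreme flasks in the head, in fractions of the solid substrate charged. In the first, the reagent share is one, so bis adduct is the equivalents divided by two: 25.0% on Tuesday's and 60.0% on Friday's. On Sunday's that gives 125%, more than the charge, so the ceiling there is 100%. In the second, each flask keeps green's share, which gives 18.5%, 44.4% and 92.5%. I reckon the real flasks lie between these, but on a weak hint: with both runs at 0.50 equiv, the share read higher in green than in amber, by 4 points, as the solid substrate charge rose, yet the two bis adduct readings behind it stand 1 point apart against a scatter of 0.5 points. The three new flasks are richer in solid substrate than green, and Friday's and Sunday's also differ from green in their equivalents.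

The forecast gives 19.3%, 43% and 78%. That is inside my band on Tuesday's, just under it on Friday's, and well under it on Sunday's, a flask it calls “dissolution-limited early, with reagent decaying meanwhile”.

The flasks give 20.3%, 54.8% and 100%, each within the band.

starting material + reagent ⇌ single product (K = 6.80 /M, k = 0.730 /M/min); starting material + reagent → other mono adduct (k = 1.30 /M/min); reagent + single product → bis adduct (k = 0.870 /M/min); reagent + other mono adduct → bis adduct (k = 3.80 /M/min); solid substrate ⇌ starting material, rate k5*(cs5 - [starting material]) while solid is left; crystals form when [starting material] > cs5 (solubility = 0.0530 M, k = 0.0350 /min); reagent ⇌ dormant form (K = 2.70, k = 0.0430 /min) Tuesday's flask ends with other mono adduct at 9.44% and reagent at 0% of its own charge. Tuesday's reagent share is 81.2%, above the 74.0% read in green, and its other mono adduct, with one reagent each, holds a further 18.9% of the reagent charge. Friday's flask has a reagent share of 91.3%, and its other mono adduct, at 10.4%, holds a further 8.69% of the reagent charge.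

The earlier runs and the new flask are simulated for substances that don't exist.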